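## Retrosynthetic overview

1. Core numbering: 7-oxabicyclo[2.2.1]heptane with C1 (bridgehead, CH3), C2 (CH, carbinol side chain endo), C3 (quaternary, CH3 endo, bromochloro chain exo), C4 (bridgehead, H), C5, C6 and O7.
2. Enabling feature: in the oxolane ring O7–C1–C2–C3–C4, O7 sits on secondary C4 next to quaternary C3 and on tertiary, methyl-bearing C1 next to C2–H. O7–C4–C3 is therefore the imprint of a trisubstituted epoxide opened at its tertiary carbon, C2–C1 that of a trisubstituted alkene, and the C5–C6 bridge is the tether that holds the two 1,5 apart.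
3. Key disconnection: C2–C3 and C1–O7 are cut together (formal [3+2] of the epoxide C–O bond across the alkene), which unravels the bicycle to an acyclic (Z)-alkene/cis-epoxide. Forward ring order: the carbocycle closes first (C2–C3), the oxolane O7–C1–C2–C3–C4 closes last (C1–O7).
4. The acyclic precursor is split at the sp2–sp3 bond next to the alkene (B-alkyl Suzuki) into two C10-size halves. Fragment A is a halogenated vinyl epoxide from neryl acetate; fragment B is a (Z)-vinyl iodide from geraniol.
5. Stereocentres: Shi epoxidation plus a bromonium relay sets C–Br, and one Sharpless epoxidation sets the carbinol. The other Sharpless epoxidation sets C4, from which C3, C2 and C1 are relayed in the key event; only a desilylation follows.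

Key step: step 15

Remark: neryl acetate, geraniol, both diethyl tartrates and the D-fructose-derived Shi ketone are taken as commercial; Li2NiBr4 is used as a preformed THF solution made from LiBr and NiBr2.

## Fragment A

Step 1
Reactants: 1 neryl acetate [(2Z)-3,7-dimethylocta-2,6-dien-1-yl acetate]
Product: 2 (6R)-6,7-epoxyneryl acetate [(2Z)-5-[(2R)-3,3-dimethyloxiran-2-yl]-3-methylpent-2-en-1-yl acetate]
Conditions: D-fructose-derived Shi ketone (30 mol %), KHSO5 (as 2KHSO5·KHSO4·K2SO4), K2CO3, Bu4NHSO4, Na2B4O7 buffer, MeCN–CH2(OMe)2–H2O, 0 °C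
Reagents that add atoms: potassium peroxymonosulfate, [K+].[O-]S(=O)(=O)OO
Why: Shi asymmetric epoxidation, in which the chiral dioxirane attacks only the electron-rich terminal trisubstituted alkene (the other one is deactivated by its allylic acetate) through the spiro transition state, so the D-fructose-derived catalyst should set the (R)-epoxide carbon.

Step 2
Reactants: 2 (6R)-6,7-epoxyneryl acetate
Product: 3 (2Z,6S)-6-bromo-7-hydroxy-3,7-dimethyloct-2-en-1-yl acetate
Conditions: Li2NiBr4, THF, 0 °C → rt; aqueous work-up
Reagents that add atoms: dilithium tetrabromonickelate, [Li+].[Li+].[Ni+2].[Br-].[Br-].[Br-].[Br-]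
Why: SN2 opening of an epoxide by soft nucleophilic bromide at the less substituted carbon, with inversion, should turn the (R)-C–O centre into the (S)-C–Br centre of the target.

Step 3
Reactants: 3 (2Z,6S)-6-bromo-7-hydroxy-3,7-dimethyloct-2-en-1-yl acetate
Product: 4 (2Z,6S)-6-bromo-7-chloro-3,7-dimethyloct-2-en-1-yl acetate
Conditions: 1-chloro-N,N,2-trimethylprop-1-en-1-amine (Ghosez reagent), CH2Cl2, 0 °C → rt
Reagents that add atoms: 1-chloro-N,N,2-trimethylprop-1-en-1-amine, CC(C)=C(Cl)N(C)C
Why: Neutral alcohol-to-chloride exchange with an α-chloroenamine, in which the activated tertiary oxygen leaves with anchimeric help from the neighbouring bromine and chloride opens the bromonium ion at its tertiary carbon, so the C–Br centre is untouched, and any regioisomeric bromohydrin from step 2 (tertiary Br, secondary OH) should funnel through the same bromonium ion to the same product.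

Step 4
Reactants: 4 (2Z,6S)-6-bromo-7-chloro-3,7-dimethyloct-2-en-1-yl acetate
Product: 5 (2Z,6S)-6-bromo-7-chloro-3,7-dimethyloct-2-en-1-ol
Conditions: K2CO3 (0.2 equiv), MeOH, 0 °C
Reagents that add atoms: none
Why: Base-catalysed transesterification (Zemplén type) at 0 °C removes the acetate much faster than carbonate in methanol can eliminate HX from the hindered dihalide, and no stereocentre is touched.

Step 5
Reactants: 5 (2Z,6S)-6-bromo-7-chloro-3,7-dimethyloct-2-en-1-ol
Product: 6 {(2R,3S)-3-[(3S)-3-bromo-4-chloro-4-methylpentyl]-3-methyloxiran-2-yl}methanol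
Conditions: Ti(OiPr)4 (10 mol %), D-(−)-diethyl tartrate (12 mol %), t-BuOOH, 4 Å MS, CH2Cl2, −20 °C
Reagents that add atoms: tert-butyl hydroperoxide, CC(C)(C)OO
Why: Sharpless asymmetric epoxidation of a (Z)-allylic alcohol, in which D-(−)-tartrate delivers oxygen to the face that gives the (2R,3S)-cis-epoxide under reagent control, the C–Br centre being too remote to interfere.

Step 6
Reactants: 6 {(2R,3S)-3-[(3S)-3-bromo-4-chloro-4-methylpentyl]-3-methyloxiran-2-yl}methanol
Product: 7 (2S,3S)-3-[(3S)-3-bromo-4-chloro-4-methylpentyl]-3-methyloxirane-2-carbaldehyde (same spatial arrangement; the C2 descriptor changes only by priority)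
Conditions: TEMPO (10 mol %), PhI(OAc)2, CH2Cl2, rt
Reagents that add atoms: none
Why: TEMPO/PhI(OAc)2 oxidation of a primary alcohol stops at the aldehyde under almost neutral conditions that leave epoxide and halides alone, and the epoxide carbons cannot enolise.

Step 7
Reactants: 7 (2S,3S)-3-[(3S)-3-bromo-4-chloro-4-methylpentyl]-3-methyloxirane-2-carbaldehyde
Product: 8 (2S,3R)-2-[(3S)-3-bromo-4-chloro-4-methylpentyl]-3-ethenyl-2-methyloxirane
Conditions: MePPh3Br, KN(SiMe3)2, THF, 0 °C; then 7, −78 → 0 °C
Reagents that add atoms: methyltriphenylphosphonium bromide, C[P+](c1ccccc1)(c1ccccc1)c1ccccc1.[Br-]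
Why: Wittig methylenation of the unhindered epoxy aldehyde at low temperature is faster than any E2 attack of the ylide on the dihalide and gives the vinyl epoxide without touching a stereocentre.

## Fragment B

Step 8
Reactants: 9 geraniol [(2E)-3,7-dimethylocta-2,6-dien-1-ol]
Product: 10 [(2S,3S)-3-methyl-3-(4-methylpent-3-en-1-yl)oxiran-2-yl]methanol
Conditions: Ti(OiPr)4 (5 mol %), L-(+)-diethyl tartrate (7 mol %), t-BuOOH, 4 Å MS, CH2Cl2, −20 °C
Reagents that add atoms: tert-butyl hydroperoxide, CC(C)(C)OO
Why: Sharpless asymmetric epoxidation with L-(+)-tartrate gives the (2S,3S)-epoxide, whose tertiary C–O centre becomes the carbinol centre of the target, while the isolated alkene does not react.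

Step 9
Reactants: 10 [(2S,3S)-3-methyl-3-(4-methylpent-3-en-1-yl)oxiran-2-yl]methanol
Product: 11 (2S,3R)-3-(iodomethyl)-2-methyl-2-(4-methylpent-3-en-1-yl)oxirane
Conditions: I2, PPh3, imidazole, CH2Cl2, 0 °C
Reagents that add atoms: iodine, [I][I]
Why: Appel-type (Garegg–Samuelsson) iodination of the primary alcohol proceeds by SN2 at CH2 and leaves both epoxide carbons untouched.

Step 10
Reactants: 11 (2S,3R)-3-(iodomethyl)-2-methyl-2-(4-methylpent-3-en-1-yl)oxirane
Product: 12 (S)-linalool [(3S)-3,7-dimethylocta-1,6-dien-3-ol]
Conditions: Zn dust, AcOH (2 equiv), EtOH, 0 °C → rt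
Reagents that add atoms: none
Why: Zinc inserts into the C–I bond and the β-oxido organozinc fragments (reductive epoxide opening, Boord-type elimination), which transposes the epoxy alcohol into the tertiary vinyl carbinol with the C–O stereocentre retained.

Step 11
Reactants: 12 (S)-linalool
Product: 13 triethyl{[(3S)-3,7-dimethylocta-1,6-dien-3-yl]oxy}silane
Conditions: Et3SiOTf, 2,6-lutidine, CH2Cl2, −78 → 0 °C
Reagents that add atoms: triethylsilyl triflate, CC[Si](CC)(CC)OS(=O)(=O)C(F)(F)F
Why: Silyl triflate/lutidine silylation is the standard way to cap a hindered tertiary alcohol, and the group masks the nucleophilic OH for the key step.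

Step 12
Reactants: 13 triethyl{[(3S)-3,7-dimethylocta-1,6-dien-3-yl]oxy}silane
Product: 15 (4S)-4-methyl-4-[(triethylsilyl)oxy]hex-5-enal, via secondary ozonide 14 (not isolated)
Conditions: O3/O2, CH2Cl2, −78 °C, stopped at one equivalent (Sudan Red 7B end point); then Me2S, −78 °C → rt
Reagents that add atoms: ozone, [O-][O+]=O
Why: Chemoselective ozonolysis (Criegee mechanism), in which ozone is consumed by the electron-rich trisubstituted alkene well before the hindered monosubstituted vinyl group, and Me2S reduces the ozonide to the aldehyde.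

Step 13
Reactants: 15 (4S)-4-methyl-4-[(triethylsilyl)oxy]hex-5-enal
Product: 16 triethyl{[(3S,6Z)-7-iodo-3-methylocta-1,6-dien-3-yl]oxy}silane
Conditions: EtPPh3I, n-BuLi, THF, rt; I2, −78 °C; NaN(SiMe3)2, −20 °C; then 15, −78 → −20 °C
Reagents that add atoms: ethyltriphenylphosphonium iodide, CC[P+](c1ccccc1)(c1ccccc1)c1ccccc1.[I-]; iodine, [I][I]
Why: Stork–Zhao-type Wittig olefination with the α-iodo ylide Ph3P=C(I)CH3 gives the (Z)-2-iodoalk-2-ene under kinetic control, which fixes the alkene geometry needed in the key step.

## Union, key step and end game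

Step 14
Reactants: 8 (2S,3R)-2-[(3S)-3-bromo-4-chloro-4-methylpentyl]-3-ethenyl-2-methyloxirane; 16 triethyl{[(3S,6Z)-7-iodo-3-methylocta-1,6-dien-3-yl]oxy}silane
Product: 18 triethyl{[(3S,6Z)-9-{(2R,3S)-3-[(3S)-3-bromo-4-chloro-4-methylpentyl]-3-methyloxiran-2-yl}-3,7-dimethylnona-1,6-dien-3-yl]oxy}silane, via B-alkyl-9-BBN adduct 17 (not isolated)
Conditions: 8, 9-BBN (1.05 equiv), THF, 0 °C → rt; H2O; then 16, Pd(dppf)Cl2 (5 mol %), AsPh3, Cs2CO3, DMF, rt
Reagents that add atoms: 9-borabicyclo[3.3.1]nonane, B1C2CCCC1CCC2 (its boron cage is carried only by 17; 18 keeps one hydrogen of it)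
Why: B-alkyl Suzuki–Miyaura coupling, in which 9-BBN adds only to the terminal vinyl group with boron at CH2, and zerovalent palladium inserts into the alkenyl C–I bond (not into the hindered alkyl halides) and couples with retention of the (Z) geometry.

Step 15
Reactants: 18 triethyl{[(3S,6Z)-9-{(2R,3S)-3-[(3S)-3-bromo-4-chloro-4-methylpentyl]-3-methyloxiran-2-yl}-3,7-dimethylnona-1,6-dien-3-yl]oxy}silane
Product: 20 triethyl{[(3S)-5-{(1S,2S,3S,4R)-3-[(3S)-3-bromo-4-chloro-4-methylpentyl]-1,3-dimethyl-7-oxabicyclo[2.2.1]heptan-2-yl}-3-methylpent-1-en-3-yl]oxy}silane, via tertiary cyclohexyl cation 19 (not isolated)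
Conditions: BF3·OEt2 (0.3 equiv), CH2Cl2 (high dilution), −78 °C; Et3N quench
Reagents that add atoms: none
Why: BF3 activates the trisubstituted epoxide, and the CH carbon of the (Z)-alkene attacks its tertiary carbon from the back through a chair transition state (6-endo at both epoxide and alkene; C2–C3 bond, carbocycle closed first) to give tertiary cation 19, whose C4 oxygen then adds across the ring to C1 through a boat (transannular 1,4-capture; C1–O7 bond, oxolane O7–C1–C2–C3–C4 closed last) and releases the Lewis acid. The closest known reaction type is the Lewis-acid epoxy-olefin cyclisation of geraniolene oxide and 6,7-epoxygeranyl esters, in which 7-oxabicyclo[2.2.1]heptanes arise by this same internal capture. C4 is carried over unchanged from the Sharpless epoxide; C3 is set by stereospecific inversion at the epoxide carbon, so the cis (nerol-derived) epoxide places the halogenated chain exo and CH3 endo; C2 is set by the (Z)-alkene geometry in the chair, which puts the side chain axial and trans to the C4 oxygen, hence endo; C1 can only be reached from the face that carries the C4 oxygen. Chemoselectivity is secured because this alkene is the only π-nucleophile that reaches the epoxide through a six-membered array, the former prenyl alkene is saturated as the bromochloride, the vinyl group is monosubstituted and remote, and the tertiary OSiEt3 oxygen is too hindered to compete. The partition of 19 should favour the ether because both long chains are axial in the first-formed chair, so the flip of C4 towards the boat relieves strain and brings oxygen over C1, while C2–H is equatorial and cannot align with the empty orbital (no hydride shift), and low temperature with a non-basic counter-ion holds back proton loss.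

Step 16
Reactants: 20 triethylsilyl ether of the target
Product: 21 target, (3S)-5-{(1S,2S,3S,4R)-3-[(3S)-3-bromo-4-chloro-4-methylpentyl]-1,3-dimethyl-7-oxabicyclo[2.2.1]heptan-2-yl}-3-methylpent-1-en-3-ol
Conditions: HF·pyridine, pyridine, THF, 0 °C
Reagents that add atoms: none
Why: Fluoride-driven Si–O cleavage under pyridine-buffered conditions frees the tertiary allylic alcohol without ionising it and leaves the ether bridge and both halides untouched.

## Compound list

1 | neryl acetate | CC(C)=CCC/C(C)=C\COC(C)=O | starting material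
2 | (6R)-6,7-epoxyneryl acetate | CC1(C)O[C@@H]1CC/C(C)=C\COC(C)=O | intermediate
3 | (2Z,6S)-6-bromo-7-hydroxy-3,7-dimethyloct-2-en-1-yl acetate | CC(C)(O)[C@@H](Br)CC/C(C)=C\COC(C)=O | intermediate
4 | (2Z,6S)-6-bromo-7-chloro-3,7-dimethyloct-2-en-1-yl acetate | CC(C)(Cl)[C@@H](Br)CC/C(C)=C\COC(C)=O | intermediate
5 | (2Z,6S)-6-bromo-7-chloro-3,7-dimethyloct-2-en-1-ol | CC(C)(Cl)[C@@H](Br)CC/C(C)=C\CO | intermediate
6 | {(2R,3S)-3-[(3S)-3-bromo-4-chloro-4-methylpentyl]-3-methyloxiran-2-yl}methanol | CC(C)(Cl)[C@@H](Br)CC[C@]1(C)O[C@@H]1CO | intermediate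
7 | (2S,3S)-3-[(3S)-3-bromo-4-chloro-4-methylpentyl]-3-methyloxirane-2-carbaldehyde | CC(C)(Cl)[C@@H](Br)CC[C@]1(C)O[C@@H]1C=O | intermediate
8 | (2S,3R)-2-[(3S)-3-bromo-4-chloro-4-methylpentyl]-3-ethenyl-2-methyloxirane | CC(C)(Cl)[C@@H](Br)CC[C@]1(C)O[C@@H]1C=C | intermediate
9 | geraniol | CC(C)=CCC/C(C)=C/CO | starting material
10 | (2S,3S)-2,3-epoxygeraniol | CC(C)=CCC[C@]1(C)O[C@H]1CO | intermediate
11 | (2S,3R)-3-(iodomethyl)-2-methyl-2-(4-methylpent-3-en-1-yl)oxirane | CC(C)=CCC[C@]1(C)O[C@H]1CI | intermediate
12 | (S)-linalool | C=C[C@@](C)(O)CCC=C(C)C | intermediate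
13 | (S)-linalool triethylsilyl ether | C=C[C@@](C)(O[Si](CC)(CC)CC)CCC=C(C)C | intermediate
14 | secondary ozonide, 3,3-dimethyl-5-{(3S)-3-methyl-3-[(triethylsilyl)oxy]pent-4-en-1-yl}-1,2,4-trioxolane (acetal carbon undefined) | C=C[C@@](C)(O[Si](CC)(CC)CC)CCC1OOC(C)(C)O1 | intermediate
15 | (4S)-4-methyl-4-[(triethylsilyl)oxy]hex-5-enal | C=C[C@@](C)(O[Si](CC)(CC)CC)CCC=O | intermediate
16 | triethyl{[(3S,6Z)-7-iodo-3-methylocta-1,6-dien-3-yl]oxy}silane | C=C[C@@](C)(O[Si](CC)(CC)CC)CC/C=C(\I)C | intermediate
17 | 9-(2-{(2R,3S)-3-[(3S)-3-bromo-4-chloro-4-methylpentyl]-3-methyloxiran-2-yl}ethyl)-9-borabicyclo[3.3.1]nonane | CC(C)(Cl)[C@@H](Br)CC[C@]1(C)O[C@@H]1CCB2C3CCCC2CCC3 | intermediate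
18 | acyclic (6Z)-alkene/cis-epoxide key precursor | C=C[C@@](C)(O[Si](CC)(CC)CC)CC/C=C(C)\CC[C@H]1O[C@@]1(C)CC[C@H](Br)C(C)(C)Cl | intermediate
19 | monocyclic tertiary 4-hydroxycyclohexyl cation (oxygen drawn free of boron) | C=C[C@@](C)(O[Si](CC)(CC)CC)CC[C@H]1[C@](C)(CC[C@H](Br)C(C)(C)Cl)[C@H](O)CC[C+]1C | intermediate
20 | triethylsilyl ether of the target | C=C[C@@](C)(O[Si](CC)(CC)CC)CC[C@H]1[C@](C)(CC[C@H](Br)C(C)(C)Cl)[C@H]2CC[C@]1(C)O2 | intermediate
21 | CNP0297543.1 | C=C[C@@](C)(O)CC[C@H]1[C@](C)(CC[C@H](Br)C(C)(C)Cl)[C@H]2CC[C@]1(C)O2 | target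

## Step count and risks

Total step count: 16. Longest linear sequence: 10 steps (steps 1–7, then 14–16).

**Step 15.**
- Cation 19 may lose a proton, or the activated epoxide may rearrange to a ketone, faster than the ring flip allows capture by oxygen.
- A boat-type attack on the other alkene face may erode the C2 configuration.
- The distal bromine may take part at the epoxide carbon.
- The allylic silyl ether may ionise.

The fallback sets out from 18 and comes back at 20, and it separates the two bond formations. The monocyclisation is run with ZrCl4 in CH2Cl2, a Lewis acid that tends to end epoxy-olefin cyclisations by proton loss. This should give the cyclohexenol F1 (20 with the C1–O7 bond replaced by a free C4–OH and a C1=C6 double bond). The ether is then closed by transannular oxymercuration with Hg(OCOCF3)2, with Markovnikov attack of the C4 hydroxyl on the methyl-bearing alkene carbon, anti to mercury. This gives the 6-endo organomercurial F2, and NaBH4/NaOH demercuration leads to 20.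

**Step 14.** The hydroxyborate complex of 17 may undergo 1,3-elimination onto the neighbouring epoxide carbon. Alternatively, the base may remove HX from the dihalide while transmetalation is slow.

The fallback sets out from 8 and 16 and comes back at 18. It takes boron out before any basic coupling and reverses the polarity.
- 8 is hydroborated as before but oxidised at once with NaBO3·4H2O to the homologous epoxy alcohol F3.
- F3 is converted by Appel-type iodination into the primary iodide F4.
- 16 is turned by t-BuLi and then ZnBr2, with retention of geometry, into the alkenylzinc bromide F5.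
- F4 and F5 are joined by a Negishi alkyl–alkenyl coupling (Pd2(dba)3, tricyclopentylphosphine, N-methylimidazole, THF). The SN2-type oxidative addition should select the primary iodide over the hindered secondary bromide.

**Step 3.** The ionising tertiary centre may eliminate to an isopropenyl group, or the bromonium ion may be captured by the internal alkene. It may also hand its bromine to the alkene of another molecule, which would erode the C–Br configuration.

The fallback sets out from 2 and comes back at 4. It reverses the order of the halogens, so that no bromonium ion is needed.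
- HCl in Et2O at −30 °C opens 2 at its tertiary carbon (Markovnikov opening) to the chlorohydrin F6, with the C–O centre intact.
- Tf2O/2,6-lutidine gives the triflate F7.
- Bu4NBr displaces the triflate with inversion to give 4.

## Further compounds

F1 | step 15 | cyclohexenol: 20 with a free C4–OH and a C1=C6 double bond in place of the C1–O7 bond | C=C[C@@](C)(O[Si](CC)(CC)CC)CC[C@H]1[C@](C)(CC[C@H](Br)C(C)(C)Cl)[C@H](O)CC=C1C
F2 | step 15 | 20 carrying a 6-endo mercury trifluoroacetate group | C=C[C@@](C)(O[Si](CC)(CC)CC)CC[C@H]1[C@](C)(CC[C@H](Br)C(C)(C)Cl)[C@H]2C[C@@H]([Hg]OC(=O)C(F)(F)F)[C@]1(C)O2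
F3 | step 14 | 2-{(2R,3S)-3-[(3S)-3-bromo-4-chloro-4-methylpentyl]-3-methyloxiran-2-yl}ethanol | CC(C)(Cl)[C@@H](Br)CC[C@]1(C)O[C@@H]1CCO
F4 | step 14 | (2S,3R)-2-[(3S)-3-bromo-4-chloro-4-methylpentyl]-3-(2-iodoethyl)-2-methyloxirane | CC(C)(Cl)[C@@H](Br)CC[C@]1(C)O[C@@H]1CCI
F5 | step 14 | (2Z,6S)-6-methyl-6-[(triethylsilyl)oxy]octa-2,7-dien-2-ylzinc bromide | C=C[C@@](C)(O[Si](CC)(CC)CC)CC/C=C(\[Zn]Br)C
F6 | step 3 | (2Z,6R)-7-chloro-6-hydroxy-3,7-dimethyloct-2-en-1-yl acetate | CC(C)(Cl)[C@H](O)CC/C(C)=C\COC(C)=O
F7 | step 3 | (2Z,6R)-7-chloro-3,7-dimethyl-6-[(trifluoromethylsulfonyl)oxy]oct-2-en-1-yl acetate | CC(C)(Cl)[C@H](OS(=O)(=O)C(F)(F)F)CC/C(C)=C\COC(C)=O
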